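**Plan**

1. Last cuts: the lower C4 carbinol goes back to a C4 ketone (final hydride step) and the free hydroxyls go back to nine benzyl ethers.
2. Key cut: the lower C2–C3 bond is opened and C2 is tied to the C3 oxygen instead, so the six-membered pyranone ring comes from a seven-membered 2-aryl-1,3-benzodioxepin-5-one. This works because C2 carries the aryl ether oxygen O1 and the 4'-oxygenated ring B (an O-aryl oxocarbenium site), while C3 carries a hydroxyl and lies α to the ring A ketone C4 (an enol carbon).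
3. Earlier cut: the upper C4–C2'(lower ring B) bond, giving a flavan-4-yl cation from (+)-dihydrorobinetin and [3,4,5-tris(benzyloxy)phenyl]methanol, whose only free ring positions are the wanted ones.
4. Forward order: upper pyran ring from the chiral pool, then the interflavanyl bond, the aldehyde, the seven-membered acetal ring fused to ring A, its contraction to the lower pyranone ring, debenzylation and C4 reduction.
5. Stereochemistry: upper C2 and C3 come from dihydrorobinetin; upper C4 from attack anti to the 3-benzyloxy group; lower C2 from catalyst-controlled face selection at the oxocarbenium ion; lower C3 (trans) from the ring-fixed enol geometry; lower C4 from axial hydride delivery.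

Key step: step 10

Remark: (+)-(2R,3R)-dihydrorobinetin is taken as the commercial chiral-pool source of the upper unit. "UF" stands for the (2R,3S,4S)-3,7-bis(benzyloxy)-2-[3,4,5-tris(benzyloxy)phenyl]chroman-4-yl group.

**Route**

Step 1
Reactants: 1 (+)-dihydrorobinetin, (2R,3R)-3,7-dihydroxy-2-(3,4,5-trihydroxyphenyl)chroman-4-one
Product: 2 (2R,3R)-7-(benzyloxy)-3-hydroxy-2-[3,4,5-tris(benzyloxy)phenyl]chroman-4-one
Conditions: BnBr (4.4 equiv), K2CO3, DMF, rt, under argon
Reagents that add atoms: benzyl bromide, BrCc1ccccc1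
Why: Williamson etherification of the four phenols under carbonate, which should leave the less acidic secondary 3-OH free and the two stereocentres untouched (argon prevents oxidation to the flavonol).

Step 2
Reactants: 2
Product: 3 (2R,3S,4R)-7-(benzyloxy)-2-[3,4,5-tris(benzyloxy)phenyl]chromane-3,4-diol
Conditions: NaBH4, THF/MeOH, 0 °C
Reagents that add atoms: none
Why: Hydride reduction of the aryl ketone, expected to give mainly the 3,4-trans diol by axial attack; the C4 configuration does not matter because C4 is ionised in step 4.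

Step 3
Reactants: 3
Product: 4 (2R,3S,4R)-3,4,7-tris(benzyloxy)-2-[3,4,5-tris(benzyloxy)phenyl]chromane
Conditions: NaH, BnBr, n-Bu4NI (cat.), DMF, 0 °C to rt
Reagents that add atoms: benzyl bromide, BrCc1ccccc1
Why: Williamson etherification of both alkoxides, the 3-O-benzyl group serving as lasting protection and the 4-O-benzyl group as the leaving group of the next step.

Step 4
Reactants: 4; 5 [3,4,5-tris(benzyloxy)phenyl]methanol (3 equiv)
Product: 6 [3,4,5-tris(benzyloxy)-2-UF-phenyl]methanol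
Conditions: TMSOTf (0.3 equiv), 4 Å MS, CH2Cl2, −78 to −40 °C, slow addition of 4; then Et3N
Reagents that add atoms: none
Why: Friedel–Crafts alkylation by the flavan-4-yl cation (stabilised by the 7-benzyloxy group and O1) at the only free ring positions of 5, which are equivalent and ortho to CH2OH, with attack anti to the 3-benzyloxy group so that the 3,4-trans (4S) isomer should predominate; excess 5 suppresses attack by ring B of 4, and O-alkylation of the CH2OH group is reversible.

Step 5
Reactants: 6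
Product: 7 3,4,5-tris(benzyloxy)-2-UF-benzaldehyde
Conditions: MnO2 (activated, excess), CH2Cl2, rt
Reagents that add atoms: none
Why: Chemoselective oxidation of the only free hydroxyl, a benzylic primary alcohol, to the aldehyde.

Step 6
Reactants: 8 1-[4-(benzyloxy)-2-hydroxyphenyl]ethan-1-one
Product: 9 {[1-(4-(benzyloxy)-2-[(tert-butyldimethylsilyl)oxy]phenyl)ethenyl]oxy}(tert-butyl)dimethylsilane
Conditions: TBSOTf (2.3 equiv), Et3N, CH2Cl2, 0 °C to rt
Reagents that add atoms: tert-butyldimethylsilyl triflate, CC(C)(C)[Si](C)(C)OS(=O)(=O)C(F)(F)F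
Why: O-silylation of the phenol and soft enolisation with O-silylation of the methyl ketone give the silyl enol ether needed for α-oxygenation.

Step 7
Reactants: 9
Product: 11 1-[4-(benzyloxy)-2-hydroxyphenyl]-2-hydroxyethan-1-one, via bis-silylated hydroxy ketone 10 (not isolated)
Conditions: mCPBA, CH2Cl2, 0 °C; then HF·pyridine, THF, 0 °C to rt
Reagents that add atoms: 3-chloroperbenzoic acid, OOC(=O)c1cccc(Cl)c1
Why: Rubottom oxidation (epoxidation of the enol silane and 1,4-silyl shift) installs the ω-oxygen, and fluoride-mediated cleavage of both silyl ethers frees the phenol/primary alcohol pair.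

Step 8
Reactants: 7; 11
Product: 13 8-(benzyloxy)-2-[3,4,5-tris(benzyloxy)-2-UF-phenyl]-2H-1,3-benzodioxepin-5(4H)-one (both epimers at the acetal carbon), via dimethyl acetal 12 (not isolated)
Conditions: HC(OMe)3, PPTS (cat.), MeOH, rt, then evaporation; 11, PPTS (cat.), PhMe, 50 °C, reduced pressure, 5 Å MS; Et3N
Reagents that add atoms: none
Why: Acid-catalysed acetal exchange in which the primary hydroxyl and then the phenol of 11 replace the two methoxy groups, driven by removal of methanol, closes the seven-membered O-aryl/O-alkyl acetal while the weak acid leaves the ketone unenolised.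

Step 9
Reactants: 13
Product: 14 {[8-(benzyloxy)-2-[3,4,5-tris(benzyloxy)-2-UF-phenyl]-2H-1,3-benzodioxepin-5-yl]oxy}trimethylsilane
Conditions: LiN(SiMe3)2, TMSCl (in situ quench), THF, −78 °C; hexane, filtration under argon, volatiles removed in high vacuum
Reagents that add atoms: chlorotrimethylsilane, C[Si](C)(C)Cl
Why: Kinetic deprotonation at the only enolisable position and O-silylation give the cyclic vinyl acetal, whose enol geometry is fixed by the ring (O3 cis to ring A) and whose acetal is inert to base.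

Step 10
Reactants: 14
Product: 16 (2R,3R)-7-(benzyloxy)-3-hydroxy-2-[3,4,5-tris(benzyloxy)-2-UF-phenyl]chroman-4-one, via 3-O-trimethylsilyl ether 15 (not isolated)
Conditions: TMSOTf (10 mol%), chiral 2-arylpyrrolidine-derived squaramide (10 mol%, the antipode that leads to 2R), t-BuOMe/PhMe, −78 °C; then aq. citric acid, THF, 0 °C
Reagents that add atoms: none
Why: Proposed new method: the squaramide-bound silyl triflate silylates the vinyl acetal oxygen O3 of the seven-membered ring, C2–O3 heterolysis gives a contact ion pair of an O-aryl oxocarbenium ion (C2, stabilised by O1 and the para-benzyloxy group of ring B) and a tethered E-1,2-bis(silyloxy)styrene, and the enol carbon that carried O3 adds to C2 while the silyl group leaves the C4 oxygen and regenerates the silyl triflate, so that C2 shifts from oxygen to carbon and O3 is expelled from the ring as the 3-silyloxy group (chromanone numbering). The closest known reaction types are the Petasis–Ferrier rearrangement and the acid-promoted ring contraction of 4,5-dihydro-1,3-dioxepines to tetrahydrofuran-3-carbaldehydes, in which the other enol carbon is the nucleophile, together with squaramide/silyl triflate ion-pair catalysis of Mukaiyama aldol additions to aryl acetals. The pyranone ring closes by a 6-(enolendo)-endo-trig Mukaiyama aldol addition, geometrically a disrotatory closure of the 2-oxoniahexatriene O1=C2, C8a=C4a, C4=C3. C3 should come out trans to C2 because the ring holds O3 on the inner side of the enol and the E-oxocarbenium ion carries its aryl group on the outer side (the trans isomer is also the stable one at this enolisable centre), and C2 (R) is set by face selection in the chiral squaramide–triflate ion pair, both acetal epimers of 14 funnelling through the same cation, so that any 2S,3S product is a diastereomer removable on silica. The step needs C-attack through C3 and not through the aryl-bearing enol carbon (which would give a 2,3-dihydrobenzofuran-3-carbaldehyde), and this is secured because attack through C3 develops the cation at C4, where ring A and the silyloxy group both stabilise it, and is the less hindered path. Ionisation on the O1 side is reversible and unproductive.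

Step 11
Reactants: 16
Product: 17 robinetinidol-(4α→2')-dihydrorobinetin, (2R,3R)-3,7-dihydroxy-2-{3,4,5-trihydroxy-2-[(2R,3S,4S)-3,7-dihydroxy-2-(3,4,5-trihydroxyphenyl)chroman-4-yl]phenyl}chroman-4-one
Conditions: H2 (1 atm), Pd(OH)2/C, THF/MeOH, rt; filtration under argon
Reagents that add atoms: none
Why: Hydrogenolysis of the nine benzyl ethers, which the aryl ketone (a vinylogous ester toward the ring A oxygens), the cyclic benzylic ether bonds and the diarylmethine C4–aryl bond should survive, as in standard proanthocyanidin deprotections.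

Step 12
Reactants: 17
Product: 18 CNP0205451.4, (2R,3S,4R)-2-{3,4,5-trihydroxy-2-[(2R,3S,4S)-3,7-dihydroxy-2-(3,4,5-trihydroxyphenyl)chroman-4-yl]phenyl}chromane-3,4,7-triol
Conditions: NaBH4, EtOH, 0 °C, under argon; acetone quench, pH 6–7; Sephadex LH-20
Reagents that add atoms: none
Why: Hydride reduction of the C4 ketone of the 2,3-trans-dihydroflavonol unit by axial attack should give mainly the 3,4-trans (4R) diol, as in the borohydride reduction of free dihydroflavonols to 2,3-trans-3,4-trans flavan-3,4-diols; deprotection comes before this step so that the acid- and hydrogenolysis-labile C4 carbinol is made last.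

**Compound list**

1 | (+)-dihydrorobinetin, (2R,3R)-3,7-dihydroxy-2-(3,4,5-trihydroxyphenyl)chroman-4-one | Oc1ccc2c(c1)O[C@H](c1cc(O)c(O)c(O)c1)[C@@H](O)C2=O | starting material
2 | (2R,3R)-7-(benzyloxy)-3-hydroxy-2-[3,4,5-tris(benzyloxy)phenyl]chroman-4-one | C(c1ccccc1)Oc1ccc2c(c1)O[C@H](c1cc(OCc3ccccc3)c(OCc3ccccc3)c(OCc3ccccc3)c1)[C@@H](O)C2=O | intermediate
3 | (2R,3S,4R)-7-(benzyloxy)-2-[3,4,5-tris(benzyloxy)phenyl]chromane-3,4-diol | C(c1ccccc1)Oc1ccc2c(c1)O[C@H](c1cc(OCc3ccccc3)c(OCc3ccccc3)c(OCc3ccccc3)c1)[C@@H](O)[C@@H]2O | intermediate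
4 | (2R,3S,4R)-3,4,7-tris(benzyloxy)-2-[3,4,5-tris(benzyloxy)phenyl]chromane | C(c1ccccc1)Oc1ccc2c(c1)O[C@H](c1cc(OCc3ccccc3)c(OCc3ccccc3)c(OCc3ccccc3)c1)[C@@H](OCc1ccccc1)[C@@H]2OCc1ccccc1 | intermediate
5 | [3,4,5-tris(benzyloxy)phenyl]methanol | OCc1cc(OCc2ccccc2)c(OCc2ccccc2)c(OCc2ccccc2)c1 | starting material
6 | [3,4,5-tris(benzyloxy)-2-UF-phenyl]methanol | C(c1ccccc1)Oc1ccc2c(c1)O[C@H](c1cc(OCc3ccccc3)c(OCc3ccccc3)c(OCc3ccccc3)c1)[C@@H](OCc1ccccc1)[C@@H]2c1c(CO)cc(OCc2ccccc2)c(OCc2ccccc2)c1OCc1ccccc1 | intermediate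
7 | 3,4,5-tris(benzyloxy)-2-UF-benzaldehyde | C(c1ccccc1)Oc1ccc2c(c1)O[C@H](c1cc(OCc3ccccc3)c(OCc3ccccc3)c(OCc3ccccc3)c1)[C@@H](OCc1ccccc1)[C@@H]2c1c(C=O)cc(OCc2ccccc2)c(OCc2ccccc2)c1OCc1ccccc1 | intermediate
8 | 1-[4-(benzyloxy)-2-hydroxyphenyl]ethan-1-one | CC(=O)c1ccc(OCc2ccccc2)cc1O | starting material
9 | {[1-(4-(benzyloxy)-2-[(tert-butyldimethylsilyl)oxy]phenyl)ethenyl]oxy}(tert-butyl)dimethylsilane | C=C(O[Si](C)(C)C(C)(C)C)c1ccc(OCc2ccccc2)cc1O[Si](C)(C)C(C)(C)C | intermediate
10 | 1-{4-(benzyloxy)-2-[(tert-butyldimethylsilyl)oxy]phenyl}-2-[(tert-butyldimethylsilyl)oxy]ethan-1-one | O=C(CO[Si](C)(C)C(C)(C)C)c1ccc(OCc2ccccc2)cc1O[Si](C)(C)C(C)(C)C | intermediate (not isolated)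
11 | 1-[4-(benzyloxy)-2-hydroxyphenyl]-2-hydroxyethan-1-one | O=C(CO)c1ccc(OCc2ccccc2)cc1O | intermediate
12 | 3,4,5-tris(benzyloxy)-2-UF-benzaldehyde dimethyl acetal | C(c1ccccc1)Oc1ccc2c(c1)O[C@H](c1cc(OCc3ccccc3)c(OCc3ccccc3)c(OCc3ccccc3)c1)[C@@H](OCc1ccccc1)[C@@H]2c1c(C(OC)OC)cc(OCc2ccccc2)c(OCc2ccccc2)c1OCc1ccccc1 | intermediate (not isolated)
13 | 8-(benzyloxy)-2-[3,4,5-tris(benzyloxy)-2-UF-phenyl]-2H-1,3-benzodioxepin-5(4H)-one, both epimers at the acetal carbon | C(c1ccccc1)Oc1ccc2c(c1)O[C@H](c1cc(OCc3ccccc3)c(OCc3ccccc3)c(OCc3ccccc3)c1)[C@@H](OCc1ccccc1)[C@@H]2c1c(C2OCC(=O)c3ccc(OCc4ccccc4)cc3O2)cc(OCc2ccccc2)c(OCc2ccccc2)c1OCc1ccccc1 | intermediate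
14 | {[8-(benzyloxy)-2-[3,4,5-tris(benzyloxy)-2-UF-phenyl]-2H-1,3-benzodioxepin-5-yl]oxy}trimethylsilane | C(c1ccccc1)Oc1ccc2c(c1)O[C@H](c1cc(OCc3ccccc3)c(OCc3ccccc3)c(OCc3ccccc3)c1)[C@@H](OCc1ccccc1)[C@@H]2c1c(C2OC=C(O[Si](C)(C)C)c3ccc(OCc4ccccc4)cc3O2)cc(OCc2ccccc2)c(OCc2ccccc2)c1OCc1ccccc1 | intermediate
15 | (2R,3R)-7-(benzyloxy)-2-[3,4,5-tris(benzyloxy)-2-UF-phenyl]-3-(trimethylsilyloxy)chroman-4-one | C(c1ccccc1)Oc1ccc2c(c1)O[C@H](c1cc(OCc3ccccc3)c(OCc3ccccc3)c(OCc3ccccc3)c1)[C@@H](OCc1ccccc1)[C@@H]2c1c([C@H]2Oc3cc(OCc4ccccc4)ccc3C(=O)[C@@H]2O[Si](C)(C)C)cc(OCc2ccccc2)c(OCc2ccccc2)c1OCc1ccccc1 | intermediate (not isolated)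
16 | (2R,3R)-7-(benzyloxy)-3-hydroxy-2-[3,4,5-tris(benzyloxy)-2-UF-phenyl]chroman-4-one | C(c1ccccc1)Oc1ccc2c(c1)O[C@H](c1cc(OCc3ccccc3)c(OCc3ccccc3)c(OCc3ccccc3)c1)[C@@H](OCc1ccccc1)[C@@H]2c1c([C@H]2Oc3cc(OCc4ccccc4)ccc3C(=O)[C@@H]2O)cc(OCc2ccccc2)c(OCc2ccccc2)c1OCc1ccccc1 | intermediate
17 | robinetinidol-(4α→2')-dihydrorobinetin | Oc1ccc2c(c1)O[C@H](c1cc(O)c(O)c(O)c1)[C@@H](O)[C@@H]2c1c([C@H]2Oc3cc(O)ccc3C(=O)[C@@H]2O)cc(O)c(O)c1O | intermediate
18 | CNP0205451.4, (2R,3S,4R)-2-{3,4,5-trihydroxy-2-[(2R,3S,4S)-3,7-dihydroxy-2-(3,4,5-trihydroxyphenyl)chroman-4-yl]phenyl}chromane-3,4,7-triol | Oc1ccc2c(c1)O[C@H](c1cc(O)c(O)c(O)c1)[C@@H](O)[C@@H]2c1c([C@H]2Oc3cc(O)ccc3[C@@H](O)[C@@H]2O)cc(O)c(O)c1O | target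

**Step count and risks**

Total steps: 12. Longest linear sequence: 10 (steps 1–5 and 8–12).

Steps most likely to fail:

1. Step 10 (ring contraction). What may go wrong: poor facial selectivity at the oxocarbenium carbon (catalyst and resident stereocentres mismatched, or the two acetal epimers collapsing stereospecifically), ionisation only on the O1 side without turnover, or C-attack through the aryl-bearing enol carbon. Fallback from 7 (with ketone 8) back to 16, by known chemistry:
   - Ketone 8 is protected (MOMCl, i-Pr2NEt, CH2Cl2) as 1-[4-(benzyloxy)-2-(methoxymethoxy)phenyl]ethan-1-one F1.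
   - Claisen–Schmidt condensation of F1 with 7 (KOH, EtOH/THF) should give (E)-1-[4-(benzyloxy)-2-(methoxymethoxy)phenyl]-3-[3,4,5-tris(benzyloxy)-2-UF-phenyl]prop-2-en-1-one F2.
   - Juliá–Colonna epoxidation (poly-L-leucine, urea–H2O2, DBU, THF) should give, under catalyst control, [4-(benzyloxy)-2-(methoxymethoxy)phenyl]{(2R,3S)-3-[3,4,5-tris(benzyloxy)-2-UF-phenyl]oxiran-2-yl}methanone F3.
   - HCl in MeOH/THF removes the MOM group, and the freed phenol opens the epoxide at the benzylic carbon with inversion (6-endo) to give 16; in this fallback the pyranone ring closes directly.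

2. Step 8 (seven-membered acetal). What may go wrong: the exchange stalls at the open mixed methyl acetal because the hydrogen-bonded phenol closes the ring slowly, or the acetal hydrolyses on isolation. Fallback from 7 and 11 back to 13: 11 is silylated (TMSCl, Et3N, CH2Cl2) to 1-[4-(benzyloxy)-2-(trimethylsilyloxy)phenyl]-2-(trimethylsilyloxy)ethan-1-one F4. F4 with 7 and catalytic TMSOTf in CH2Cl2 at −78 °C should give 13 by silyl-transfer acetalisation, driven irreversibly by formation of hexamethyldisiloxane and not by removal of methanol from an equilibrium.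

3. Step 4 (interflavanyl bond). What may go wrong: acid-induced self-condensation or O-alkylation of the unprotected benzylic alcohol, attack by ring B of 4 on its own cation, or erosion of 3,4-trans selectivity at the hindered position. Fallback from 5 (and 4) back to 6: 5 is silylated (TIPSCl, imidazole, DMF) to triisopropyl{[3,4,5-tris(benzyloxy)phenyl]methoxy}silane F5. F5 is coupled with 4 under the same TMSOTf activation to triisopropyl{[3,4,5-tris(benzyloxy)-2-UF-phenyl]methoxy}silane F6, and TBAF in THF releases 6.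

**Further compounds**

F1 | step 10 | 1-[4-(benzyloxy)-2-(methoxymethoxy)phenyl]ethan-1-one | CC(=O)c1ccc(OCc2ccccc2)cc1OCOC
F2 | step 10 | (E)-1-[4-(benzyloxy)-2-(methoxymethoxy)phenyl]-3-[3,4,5-tris(benzyloxy)-2-UF-phenyl]prop-2-en-1-one | C(c1ccccc1)Oc1ccc2c(c1)O[C@H](c1cc(OCc3ccccc3)c(OCc3ccccc3)c(OCc3ccccc3)c1)[C@@H](OCc1ccccc1)[C@@H]2c1c(/C=C/C(=O)c3ccc(OCc4ccccc4)cc3OCOC)cc(OCc2ccccc2)c(OCc2ccccc2)c1OCc1ccccc1
F3 | step 10 | [4-(benzyloxy)-2-(methoxymethoxy)phenyl]{(2R,3S)-3-[3,4,5-tris(benzyloxy)-2-UF-phenyl]oxiran-2-yl}methanone | C(c1ccccc1)Oc1ccc2c(c1)O[C@H](c1cc(OCc3ccccc3)c(OCc3ccccc3)c(OCc3ccccc3)c1)[C@@H](OCc1ccccc1)[C@@H]2c1c([C@@H]3O[C@H]3C(=O)c3ccc(OCc4ccccc4)cc3OCOC)cc(OCc2ccccc2)c(OCc2ccccc2)c1OCc1ccccc1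
F4 | step 8 | 1-[4-(benzyloxy)-2-(trimethylsilyloxy)phenyl]-2-(trimethylsilyloxy)ethan-1-one | C[Si](C)(C)OCC(=O)c1ccc(OCc2ccccc2)cc1O[Si](C)(C)C
F5 | step 4 | triisopropyl{[3,4,5-tris(benzyloxy)phenyl]methoxy}silane | CC(C)[Si](OCc1cc(OCc2ccccc2)c(OCc2ccccc2)c(OCc2ccccc2)c1)(C(C)C)C(C)C
F6 | step 4 | triisopropyl{[3,4,5-tris(benzyloxy)-2-UF-phenyl]methoxy}silane | C(c1ccccc1)Oc1ccc2c(c1)O[C@H](c1cc(OCc3ccccc3)c(OCc3ccccc3)c(OCc3ccccc3)c1)[C@@H](OCc1ccccc1)[C@@H]2c1c(CO[Si](C(C)C)(C(C)C)C(C)C)cc(OCc2ccccc2)c(OCc2ccccc2)c1OCc1ccccc1
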